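**Plan**
- Retrosynthesis: remove seven benzyl ethers and one aryl triflate; carbinol from the aryl ketone; cut the indane at C3–C3a (Friedel–Crafts) and re-join C1–C3 as a donor–acceptor cyclopropane, itself cut into a benzylic sulfonium ylide (future indane C2) and an α-aryl chalcone; cut the dihydrobenzofuran at O1–C7a and C3a–C3.
- Enabling feature: C7a and C3a are neighbouring carbons of the benzofuran benzene ring and map onto an aryne; O1–C2–C3 of the furan ring maps onto the O–C–C of a trans-stilbene oxide; C4, the later link to the indane, sits beside the triple bond and is carried as bromine.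
- Forward order: dihydrofuran ring first (aryne + epoxide), then bromine becomes the ylide carbon, the cyclopropane is a temporary ring, and its opening closes the indane five-membered ring last.
- Stereochemistry: benzofuran C2 from a Shi epoxide (its C–O bond is retained), C3 by trans-selective ion-pair collapse; indane C2 from a chiral sulfonium ylide; indane C3 and C1 by trans-selective ring closure and base equilibration; carbinol by CBS reduction.
- Helpers: Br (aryne regiocontrol, then handle), 4-OTf (steers C–O scission, shields the benzylic ether from acid, removed in step 14), cyclopropane (erased in step 12).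

Key step: step 6

Assumption: 8, both enantiomers of the fructose-derived epoxidation ketone and both enantiomers of 16 are taken as purchasable, and the (1R,4R,5R)-sulfide is assumed to fix the ylide carbon in the sense it shows in (R,R)-selective epoxidations; if the sense is opposite, its (1S,4S,5S)-enantiomer is used in step 8.

Numbering used: indane C1 carries the acyl/carbinol carbon, C2 the benzofuranyl group, C3 the 4-oxyphenyl group, oxygens at C4 and C6. BF stands for the group (2R,3R)-6-(benzyloxy)-3-[3,5-bis(benzyloxy)phenyl]-2-(4-{[(trifluoromethyl)sulfonyl]oxy}phenyl)-2,3-dihydro-1-benzofuran-4-yl.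

Step 1
Reactants: 1 4-(benzyloxy)phenol
Product: 2 4-(benzyloxy)-2,6-dibromophenol
Conditions: NBS (2.05 equiv), i-Pr2NH (10 mol %), CH2Cl2, 0 °C to rt
Reagents that add atoms: N-bromosuccinimide, O=C1CCC(=O)N1Br
Why: Electrophilic aromatic bromination in which the free hydroxyl sends both bromines ortho because the para position is blocked by the benzyloxy group; no stereocentre is formed.

Step 2
Reactants: 2 4-(benzyloxy)-2,6-dibromophenol
Product: 5 4-(benzyloxy)-2-bromo-6-(trimethylsilyl)phenyl trifluoromethanesulfonate, via silyl ether 3 (not isolated), via lithium phenolate 4 (not isolated)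
Conditions: HN(SiMe3)2, THF, 70 °C, evaporate; n-BuLi (1.05 equiv), THF, −78 °C to rt; Tf2O, −78 °C to rt
Reagents that add atoms: hexamethyldisilazane, C[Si](C)(C)N[Si](C)(C)C; trifluoromethanesulfonic anhydride, O=S(=O)(OS(=O)(=O)C(F)(F)F)C(F)(F)F
Why: O-silylation, bromine–lithium exchange with anionic O-to-C silyl migration (retro-Brook rearrangement) and O-triflation is the standard one-pot entry from an ortho-bromophenol to an ortho-silylaryl triflate, and the second bromine stays as the later regiocontrol element.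

Step 3
Reactants: 6 1,3-bis(benzyloxy)-5-(bromomethyl)benzene
Product: 7 diethyl [3,5-bis(benzyloxy)benzyl]phosphonate
Conditions: P(OEt)3 (neat), 130 °C
Reagents that add atoms: triethyl phosphite, CCOP(OCC)OCC
Why: Michaelis–Arbuzov reaction of a primary benzylic bromide, driven by loss of bromoethane.

Step 4
Reactants: 7 diethyl [3,5-bis(benzyloxy)benzyl]phosphonate; 8 4-formylphenyl trifluoromethanesulfonate
Product: 9 4-{(E)-2-[3,5-bis(benzyloxy)phenyl]ethenyl}phenyl trifluoromethanesulfonate
Conditions: NaH, THF, 0 °C; then 8, 0 °C to rt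
Reagents that add atoms: none
Why: Horner–Wadsworth–Emmons olefination of a benzylic phosphonate with an aryl aldehyde, which gives the E-stilbene, while the aryl triflate is not attacked by the soft stabilised carbanion.

Step 5
Reactants: 9 4-{(E)-2-[3,5-bis(benzyloxy)phenyl]ethenyl}phenyl trifluoromethanesulfonate
Product: 10 4-{(2S,3S)-3-[3,5-bis(benzyloxy)phenyl]oxiran-2-yl}phenyl trifluoromethanesulfonate
Conditions: L-fructose-derived enantiomer of the Shi ketone (30 mol %), KHSO5 (Oxone), K2CO3, Bu4NHSO4, MeCN/dimethoxymethane/aq. Na2B4O7 buffer, 0 °C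
Reagents that add atoms: potassium peroxymonosulfate, [K+].[O-]S(=O)(=O)OO
Why: Shi asymmetric epoxidation of a trans-stilbene through the spiro dioxirane transition state, in which the L-fructose-derived ketone delivers oxygen to the face that gives the (S,S)-trans-epoxide, both stereocentres being set by the catalyst.

Step 6
Reactants: 5 4-(benzyloxy)-2-bromo-6-(trimethylsilyl)phenyl trifluoromethanesulfonate; 10 4-{(2S,3S)-3-[3,5-bis(benzyloxy)phenyl]oxiran-2-yl}phenyl trifluoromethanesulfonate
Product: 13 4-[(2R,3R)-6-(benzyloxy)-3-[3,5-bis(benzyloxy)phenyl]-4-bromo-2,3-dihydro-1-benzofuran-2-yl]phenyl trifluoromethanesulfonate (BF–Br), via aryne 11 (not isolated), via oxiranium zwitterion 12 (not isolated)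
Conditions: CsF (3 equiv), MeCN–toluene 1:1, 25 °C, 5 added over 6 h to 10 (2 equiv, excess recovered)
Reagents that add atoms: none
Why: Proposed new method: fluoride-induced 1,2-elimination of 5 gives aryne 11, the oxirane oxygen of 10 adds to the aryne carbon remote from bromine (the inductively withdrawing C–Br bond beside the triple bond distorts the aryne and places the developing carbanion ortho to bromine, while the benzyloxy group two positions away is nearly neutral), and the ortho-carbanion/oxiranium zwitterion 12 collapses by transfer of a benzylic carbon from oxygen to the carbanion. The closest known reaction type is the insertion of arynes into the benzylic C–O bond of styrene oxide to give 3-aryl-2,3-dihydrobenzofurans, together with the three-component couplings of arynes with cyclic ethers that pass through the same oxonium zwitterions; a trans-2,3-diaryloxirane with transfer of chirality has not been used. The five-membered ring is closed by a formal [3+2] annulation, that is ring expansion of the oxiranium through front-side, ion-pair C–C bond formation, because backside attack is geometrically impossible for a nucleophile held two atoms from the leaving oxygen. C2 keeps the configuration of the epoxide carbon because its C–O bond is never broken, and C3 is set in the ion-pair collapse, which gives the trans-2,3-diaryl arrangement from the trans-epoxide by retention and, if the benzylic cation lives long enough to rotate, still by thermodynamic preference, so that any cis-epoxide converges on the same product. Two selectivities are needed: the aryne regiochemistry, secured by the bromine at the future C4, and scission of the C–O bond at the carbon bearing the 3,5-bis(benzyloxy)phenyl group, secured by the electron-poor 4-triflyloxyphenyl ring, which destabilises positive charge at the other benzylic carbon.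

Step 7
Reactants: 13 BF–Br
Product: 15 BF–CH2OH, via aldehyde 14 (not isolated)
Conditions: n-BuLi (1.05 equiv), THF, −95 °C; DMF, −95 to −40 °C; then AcOH/MeOH, NaBH4, −40 to 0 °C
Reagents that add atoms: N,N-dimethylformamide, CN(C)C=O
Why: Bromine–lithium exchange is faster than attack on the remote aryl triflate at low temperature, the aryllithium is formylated by DMF (Bouveault formylation) and the aldehyde is reduced in the same flask by borohydride; no stereocentre is touched.

Step 8
Reactants: 15 BF–CH2OH; 16 (1R,4R,5R)-4,7,7-trimethyl-6-thiabicyclo[3.2.1]octane (isothiocineole)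
Product: 18 (1R,4R,5R)-6-(BF-methyl)-4,7,7-trimethyl-6-thiabicyclo[3.2.1]octan-6-ium trifluoromethanesulfonate, via benzylic bromide 17 (not isolated)
Conditions: CBr4, PPh3, CH2Cl2, 0 °C; then 16, LiOTf, CH2Cl2/H2O, rt
Reagents that add atoms: lithium trifluoromethanesulfonate, [Li+].[O-]S(=O)(=O)C(F)(F)F; tetrabromomethane, BrC(Br)(Br)Br (its bromine stays only in 17)
Why: Appel bromination followed by SN2 alkylation of the sulfide, made irreversible by exchange of bromide for triflate, avoids any benzylic cation next to the electron-rich aryl ring, and the benzyl group enters on the less hindered sulfur lone pair to give one sulfonium diastereomer.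

Step 9
Reactants: 19 1-[4-(benzyloxy)phenyl]ethan-1-one; 20 1,3-bis(benzyloxy)-5-bromobenzene
Product: 21 1-[4-(benzyloxy)phenyl]-2-[3,5-bis(benzyloxy)phenyl]ethan-1-one
Conditions: Pd2(dba)3 (1 mol %), Xantphos (2.4 mol %), NaOtBu, THF, 70 °C
Reagents that add atoms: none
Why: Palladium-catalysed α-arylation of an aryl methyl ketone enolate with an aryl bromide, which stops at monoarylation with a wide-bite-angle bisphosphine.

Step 10
Reactants: 21 1-[4-(benzyloxy)phenyl]-2-[3,5-bis(benzyloxy)phenyl]ethan-1-one; 22 4-(benzyloxy)benzaldehyde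
Product: 23 (2E)-1,3-bis[4-(benzyloxy)phenyl]-2-[3,5-bis(benzyloxy)phenyl]prop-2-en-1-one
Conditions: piperidine, AcOH (cat.), toluene, reflux, Dean–Stark
Reagents that add atoms: none
Why: Knoevenagel-type aldol condensation of a deoxybenzoin with an aryl aldehyde, which gives the isomer with aroyl and β-aryl groups trans as the thermodynamic product.

Step 11
Reactants: 18 sulfonium triflate; 23 (2E)-1,3-bis[4-(benzyloxy)phenyl]-2-[3,5-bis(benzyloxy)phenyl]prop-2-en-1-one
Product: 25 [4-(benzyloxy)phenyl]{1-[3,5-bis(benzyloxy)phenyl]-2-[4-(benzyloxy)phenyl]-3-BF-cyclopropyl}methanone (BF-bearing carbon configured as in the SMILES; the two CH-aryl groups trans), via sulfonium ylide 24 (not isolated)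
Conditions: LiN(SiMe3)2 (1.0 equiv), THF, −78 °C; then 23 (1.5 equiv), −78 to 0 °C
Reagents that add atoms: none
Why: Michael-initiated ring closure (Corey–Chaykovsky-type cyclopropanation) in which the ylide adds to the β-carbon of 23 through the face left open by the bicyclic sulfide and the enolate then displaces the sulfide with inversion, so the configuration of the ylide carbon (future indane C2) is reagent-controlled, while the other two ring stereocentres are erased in step 12 and need no control.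

Step 12
Reactants: 25 donor–acceptor cyclopropane
Product: 27 [4-(benzyloxy)phenyl]{(1S,2R,3S)-4,6-bis(benzyloxy)-3-[4-(benzyloxy)phenyl]-2-BF-2,3-dihydro-1H-inden-1-yl}methanone, via ring-opened zwitterion 26 (not isolated)
Conditions: Sc(OTf)3 (10 mol %), CH2Cl2, 0 °C to rt; then DBU (0.2 equiv), rt
Reagents that add atoms: none
Why: Lewis-acid opening of the donor–acceptor cyclopropane at the bond between the 4-benzyloxyphenyl-bearing and acyl-bearing carbons gives a para-alkoxybenzylic cation beside an enolate, which is trapped in an intramolecular Friedel–Crafts alkylation by the doubly activated ortho position of the 3,5-bis(benzyloxy)phenyl ring (five-ring closure from the adjacent carbon, favoured over seven-ring closure by the remote aryl group and over reversible O-trapping), the new C3 forming trans to the benzofuranyl group as in related cation cyclisations to 1,2-trans-indanes and the acyl-bearing C1 being equilibrated by DBU to the all-trans isomer, while C2 is untouched.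

Step 13
Reactants: 27 indanyl aryl ketone
Product: 28 (S)-[4-(benzyloxy)phenyl]{(1S,2R,3S)-4,6-bis(benzyloxy)-3-[4-(benzyloxy)phenyl]-2-BF-2,3-dihydro-1H-inden-1-yl}methanol
Conditions: 2-methyl-CBS-oxazaborolidine (1 equiv, the enantiomer that furnishes the (S)-carbinol), BH3·SMe2, toluene/THF, −20 °C; MeOH quench
Reagents that add atoms: none
Why: Corey–Bakshi–Shibata reduction in which, with the ketone aryl group as the large substituent, the chosen oxazaborolidine enantiomer delivers hydride to the face that gives the (S)-carbinol, the same face that a Felkin–Anh arrangement with the fused aryl carbon anti to the hydride favours, so reagent and substrate control are expected to reinforce each other.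

Step 14
Reactants: 28 carbinol
Product: 29 (S)-[4-(benzyloxy)phenyl]{(1S,2R,3S)-4,6-bis(benzyloxy)-3-[4-(benzyloxy)phenyl]-2-[(2R,3R)-6-(benzyloxy)-3-[3,5-bis(benzyloxy)phenyl]-2-(4-hydroxyphenyl)-2,3-dihydro-1-benzofuran-4-yl]-2,3-dihydro-1H-inden-1-yl}methanol
Conditions: Et4NOH (aq., 3 equiv), 1,4-dioxane, rt; NH4Cl work-up
Reagents that add atoms: none
Why: Hydroxide attacks the sulfonyl sulfur of the aryl triflate (S–O cleavage) and frees the phenol under conditions that leave benzyl ethers, the benzylic carbinol and all stereocentres untouched.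

Step 15
Reactants: 29 heptabenzyl ether
Product: 30 (S)-[(1S,2R,3S)-2-[(2R,3R)-3-(3,5-dihydroxyphenyl)-6-hydroxy-2-(4-hydroxyphenyl)-2,3-dihydro-1-benzofuran-4-yl]-4,6-dihydroxy-3-(4-hydroxyphenyl)-2,3-dihydro-1H-inden-1-yl](4-hydroxyphenyl)methanol (CNP0175860.1)
Conditions: H2 (1 atm), Pd(OH)2/C, THF/MeOH 1:1, rt, stopped at full debenzylation
Reagents that add atoms: none
Why: Catalytic hydrogenolysis of the seven aryl benzyl ethers under neutral conditions, under which the secondary benzylic alcohol and the cyclic benzylic ether of the dihydrobenzofuran are cleaved much more slowly; no stereocentre is touched.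

**Compound list**
1 | 4-(benzyloxy)phenol | Oc1ccc(OCc2ccccc2)cc1 | starting material
2 | 4-(benzyloxy)-2,6-dibromophenol | Oc1c(Br)cc(OCc2ccccc2)cc1Br | intermediate
3 | [4-(benzyloxy)-2,6-dibromophenoxy]trimethylsilane | C[Si](C)(C)Oc1c(Br)cc(OCc2ccccc2)cc1Br | intermediate
4 | lithium 4-(benzyloxy)-2-bromo-6-(trimethylsilyl)phenolate | [Li+].[O-]c1c(Br)cc(OCc2ccccc2)cc1[Si](C)(C)C | intermediate
5 | 4-(benzyloxy)-2-bromo-6-(trimethylsilyl)phenyl trifluoromethanesulfonate | C[Si](C)(C)c1cc(OCc2ccccc2)cc(Br)c1OS(=O)(=O)C(F)(F)F | intermediate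
6 | 1,3-bis(benzyloxy)-5-(bromomethyl)benzene | BrCc1cc(OCc2ccccc2)cc(OCc2ccccc2)c1 | starting material
7 | diethyl [3,5-bis(benzyloxy)benzyl]phosphonate | CCOP(=O)(Cc1cc(OCc2ccccc2)cc(OCc2ccccc2)c1)OCC | intermediate
8 | 4-formylphenyl trifluoromethanesulfonate | O=Cc1ccc(OS(=O)(=O)C(F)(F)F)cc1 | starting material
9 | 4-{(E)-2-[3,5-bis(benzyloxy)phenyl]ethenyl}phenyl trifluoromethanesulfonate | FC(F)(F)S(=O)(=O)Oc1ccc(/C=C/c2cc(OCc3ccccc3)cc(OCc3ccccc3)c2)cc1 | intermediate
10 | 4-{(2S,3S)-3-[3,5-bis(benzyloxy)phenyl]oxiran-2-yl}phenyl trifluoromethanesulfonate | C(c1ccccc1)Oc1cc(OCc2ccccc2)cc(c1)[C@H]1[C@H](c2ccc(OS(=O)(=O)C(F)(F)F)cc2)O1 | intermediate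
11 | 5-(benzyloxy)-3-bromobenzyne | BrC1=CC(OCc2ccccc2)=CC#C1 | intermediate
12 | oxiranium zwitterion (oxygen of 10 bonded to C1 of a 5-(benzyloxy)-3-bromophenyl group whose C2, between C–O and C–Br, is the carbanion) | Brc1cc(OCc2ccccc2)cc([c-]1)[O+]1[C@@H](c2ccc(OS(=O)(=O)C(F)(F)F)cc2)[C@@H]1c1cc(OCc2ccccc2)cc(OCc2ccccc2)c1 | intermediate
13 | 4-[(2R,3R)-6-(benzyloxy)-3-[3,5-bis(benzyloxy)phenyl]-4-bromo-2,3-dihydro-1-benzofuran-2-yl]phenyl trifluoromethanesulfonate (BF–Br) | Brc1cc(OCc2ccccc2)cc2c1[C@@H](c1cc(OCc3ccccc3)cc(OCc3ccccc3)c1)[C@H](c1ccc(OS(=O)(=O)C(F)(F)F)cc1)O2 | intermediate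
14 | 4-[(2R,3R)-6-(benzyloxy)-3-[3,5-bis(benzyloxy)phenyl]-4-formyl-2,3-dihydro-1-benzofuran-2-yl]phenyl trifluoromethanesulfonate (BF–CHO) | O=Cc1cc(OCc2ccccc2)cc2c1[C@@H](c1cc(OCc3ccccc3)cc(OCc3ccccc3)c1)[C@H](c1ccc(OS(=O)(=O)C(F)(F)F)cc1)O2 | intermediate
15 | 4-[(2R,3R)-6-(benzyloxy)-3-[3,5-bis(benzyloxy)phenyl]-4-(hydroxymethyl)-2,3-dihydro-1-benzofuran-2-yl]phenyl trifluoromethanesulfonate (BF–CH2OH) | OCc1cc(OCc2ccccc2)cc2c1[C@@H](c1cc(OCc3ccccc3)cc(OCc3ccccc3)c1)[C@H](c1ccc(OS(=O)(=O)C(F)(F)F)cc1)O2 | intermediate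
16 | (1R,4R,5R)-4,7,7-trimethyl-6-thiabicyclo[3.2.1]octane (isothiocineole) | C[C@@H]1CC[C@@H]2C[C@H]1SC2(C)C | starting material
17 | 4-[(2R,3R)-6-(benzyloxy)-3-[3,5-bis(benzyloxy)phenyl]-4-(bromomethyl)-2,3-dihydro-1-benzofuran-2-yl]phenyl trifluoromethanesulfonate (BF–CH2Br) | BrCc1cc(OCc2ccccc2)cc2c1[C@@H](c1cc(OCc3ccccc3)cc(OCc3ccccc3)c1)[C@H](c1ccc(OS(=O)(=O)C(F)(F)F)cc1)O2 | intermediate
18 | (1R,4R,5R)-6-(BF-methyl)-4,7,7-trimethyl-6-thiabicyclo[3.2.1]octan-6-ium trifluoromethanesulfonate (one sulfonium diastereomer) | C[C@@H]1CC[C@@H]2C[C@H]1[S+](Cc1cc(OCc3ccccc3)cc3c1[C@@H](c1cc(OCc4ccccc4)cc(OCc4ccccc4)c1)[C@H](c1ccc(OS(=O)(=O)C(F)(F)F)cc1)O3)C2(C)C.[O-]S(=O)(=O)C(F)(F)F | intermediate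
19 | 1-[4-(benzyloxy)phenyl]ethan-1-one | CC(=O)c1ccc(OCc2ccccc2)cc1 | starting material
20 | 1,3-bis(benzyloxy)-5-bromobenzene | Brc1cc(OCc2ccccc2)cc(OCc2ccccc2)c1 | starting material
21 | 1-[4-(benzyloxy)phenyl]-2-[3,5-bis(benzyloxy)phenyl]ethan-1-one | O=C(Cc1cc(OCc2ccccc2)cc(OCc2ccccc2)c1)c1ccc(OCc2ccccc2)cc1 | intermediate
22 | 4-(benzyloxy)benzaldehyde | O=Cc1ccc(OCc2ccccc2)cc1 | starting material
23 | (2E)-1,3-bis[4-(benzyloxy)phenyl]-2-[3,5-bis(benzyloxy)phenyl]prop-2-en-1-one | O=C(c1ccc(OCc2ccccc2)cc1)/C(c1cc(OCc2ccccc2)cc(OCc2ccccc2)c1)=C/c1ccc(OCc2ccccc2)cc1 | intermediate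
24 | sulfonium ylide of 18 (carbanion at the benzylic carbon) | C[C@@H]1CC[C@@H]2C[C@H]1[S+]([CH-]c1cc(OCc3ccccc3)cc3c1[C@@H](c1cc(OCc4ccccc4)cc(OCc4ccccc4)c1)[C@H](c1ccc(OS(=O)(=O)C(F)(F)F)cc1)O3)C2(C)C | intermediate
25 | [4-(benzyloxy)phenyl]{1-[3,5-bis(benzyloxy)phenyl]-2-[4-(benzyloxy)phenyl]-3-BF-cyclopropyl}methanone (CH-aryl groups trans, aroyl cis to BF) | O=C(c1ccc(OCc2ccccc2)cc1)[C@]1(c2cc(OCc3ccccc3)cc(OCc3ccccc3)c2)[C@H](c2cc(OCc3ccccc3)cc3c2[C@@H](c2cc(OCc4ccccc4)cc(OCc4ccccc4)c2)[C@H](c2ccc(OS(=O)(=O)C(F)(F)F)cc2)O3)[C@H]1c1ccc(OCc2ccccc2)cc1 | intermediate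
26 | ring-opened 1,3-zwitterion of 25 (enolate and 4-benzyloxybenzylic cation, drawn metal-free) | [O-]C(c1ccc(OCc2ccccc2)cc1)=C(c1cc(OCc2ccccc2)cc(OCc2ccccc2)c1)[C@H](c1cc(OCc2ccccc2)cc2c1[C@@H](c1cc(OCc3ccccc3)cc(OCc3ccccc3)c1)[C@H](c1ccc(OS(=O)(=O)C(F)(F)F)cc1)O2)[CH+]c1ccc(OCc2ccccc2)cc1 | intermediate
27 | [4-(benzyloxy)phenyl]{(1S,2R,3S)-4,6-bis(benzyloxy)-3-[4-(benzyloxy)phenyl]-2-BF-2,3-dihydro-1H-inden-1-yl}methanone | C(c1ccccc1)Oc1ccc([C@H]2c3c(OCc4ccccc4)cc(OCc4ccccc4)cc3[C@@H](C(=O)c3ccc(OCc4ccccc4)cc3)[C@@H]2c2cc(OCc3ccccc3)cc3c2[C@@H](c2cc(OCc4ccccc4)cc(OCc4ccccc4)c2)[C@H](c2ccc(OS(=O)(=O)C(F)(F)F)cc2)O3)cc1 | intermediate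
28 | (S)-[4-(benzyloxy)phenyl]{(1S,2R,3S)-4,6-bis(benzyloxy)-3-[4-(benzyloxy)phenyl]-2-BF-2,3-dihydro-1H-inden-1-yl}methanol | C(c1ccccc1)Oc1ccc([C@H]2c3c(OCc4ccccc4)cc(OCc4ccccc4)cc3[C@@H]([C@H](O)c3ccc(OCc4ccccc4)cc3)[C@@H]2c2cc(OCc3ccccc3)cc3c2[C@@H](c2cc(OCc4ccccc4)cc(OCc4ccccc4)c2)[C@H](c2ccc(OS(=O)(=O)C(F)(F)F)cc2)O3)cc1 | intermediate
29 | the 4-hydroxyphenyl analogue of 28 (triflate replaced by OH) | C(c1ccccc1)Oc1ccc([C@H]2c3c(OCc4ccccc4)cc(OCc4ccccc4)cc3[C@@H]([C@H](O)c3ccc(OCc4ccccc4)cc3)[C@@H]2c2cc(OCc3ccccc3)cc3c2[C@@H](c2cc(OCc4ccccc4)cc(OCc4ccccc4)c2)[C@H](c2ccc(O)cc2)O3)cc1 | intermediate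
30 | (S)-[(1S,2R,3S)-2-[(2R,3R)-3-(3,5-dihydroxyphenyl)-6-hydroxy-2-(4-hydroxyphenyl)-2,3-dihydro-1-benzofuran-4-yl]-4,6-dihydroxy-3-(4-hydroxyphenyl)-2,3-dihydro-1H-inden-1-yl](4-hydroxyphenyl)methanol | Oc1ccc([C@H]2c3c(O)cc(O)cc3[C@@H]([C@H](O)c3ccc(O)cc3)[C@@H]2c2cc(O)cc3c2[C@@H](c2cc(O)cc(O)c2)[C@H](c2ccc(O)cc2)O3)cc1 | target

**Step count and risks**
Total: 15 steps. Longest linear sequence: 11 steps (3, 4, 5, 6, 7, 8, 11, 12, 13, 14, 15, from 6).

Step 6 (proposed new method). What may go wrong: slow capture of the aryne by the weakly basic, hindered oxirane oxygen, so that aryne self-reaction or fluoride addition wins; scission of the other benzylic C–O bond if the triflate bias is too small; 1,2-hydride shift in the opened ion pair; loss of bromide from the ortho-bromoaryl anion. Fallback by known chemistry, from 5 back to 13: CsF in DMF (reagent and solvent) followed by aqueous acid gives, by the known insertion of the aryne into the formamide C=O bond with the same bromine-controlled regiochemistry, the salicylaldehyde F1 (4-(benzyloxy)-2-bromo-6-hydroxybenzaldehyde). Addition of the Grignard reagent F2 (3,5-bis(benzyloxy)phenylmagnesium bromide, from 20 and Mg) gives the benzhydrol F3. TolSO2Na/HCO2H turns it into the sulfone F4, a standard ortho-quinone methide precursor. With Cs2CO3 in CH2Cl2, F4 loses sulfinate and the quinone methide is taken up in a [4+1] annulation by the ylide of the sulfonium salt F5 (from 4-(bromomethyl)phenyl trifluoromethanesulfonate and the (1S,4S,5S)-enantiomer of 16), giving 13. C2 is then set by the ylide face and C3 by the trans-selective ring closure.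

Step 11. What may go wrong: slow Michael addition because both the ortho-substituted ylide and the α-aryl enone are congested; O-alkylation of the enolate to a dihydrofuran that cannot ionise at the right carbon; incomplete facial control.

Step 13. What may go wrong: hydride delivery to the other carbonyl face if substrate control overrides the catalyst, or sluggish reduction of the hindered ketone. Fallback, from 27 back to 29: NaBH4/CeCl3 in MeOH/THF (substrate control) gives the epimeric (R)-carbinol F6. Mitsunobu reaction with 4-nitrobenzoic acid (PPh3, DIAD, THF, 0 °C) inverts it to the (S)-ester F7. Et4NOH in dioxane then removes the ester together with the aryl triflate and returns the route at 29.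

**Further compounds**
F1 | step 6 | 4-(benzyloxy)-2-bromo-6-hydroxybenzaldehyde | O=Cc1c(Br)cc(OCc2ccccc2)cc1O
F2 | step 6 | 3,5-bis(benzyloxy)phenylmagnesium bromide | Br[Mg]c1cc(OCc2ccccc2)cc(OCc2ccccc2)c1
F3 | step 6 | 5-(benzyloxy)-2-{[3,5-bis(benzyloxy)phenyl](hydroxy)methyl}-3-bromophenol (racemic) | OC(c1cc(OCc2ccccc2)cc(OCc2ccccc2)c1)c1c(Br)cc(OCc2ccccc2)cc1O
F4 | step 6 | 5-(benzyloxy)-2-{[3,5-bis(benzyloxy)phenyl](4-methylbenzenesulfonyl)methyl}-3-bromophenol (racemic) | Cc1ccc(cc1)S(=O)(=O)C(c1cc(OCc2ccccc2)cc(OCc2ccccc2)c1)c1c(Br)cc(OCc2ccccc2)cc1O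
F5 | step 6 | (1S,4S,5S)-4,7,7-trimethyl-6-(4-{[(trifluoromethyl)sulfonyl]oxy}benzyl)-6-thiabicyclo[3.2.1]octan-6-ium trifluoromethanesulfonate | C[C@H]1CC[C@H]2C[C@@H]1[S+](Cc1ccc(OS(=O)(=O)C(F)(F)F)cc1)C2(C)C.[O-]S(=O)(=O)C(F)(F)F
F6 | step 13 | (R)-carbinol epimer of 28 | C(c1ccccc1)Oc1ccc([C@H]2c3c(OCc4ccccc4)cc(OCc4ccccc4)cc3[C@@H]([C@@H](O)c3ccc(OCc4ccccc4)cc3)[C@@H]2c2cc(OCc3ccccc3)cc3c2[C@@H](c2cc(OCc4ccccc4)cc(OCc4ccccc4)c2)[C@H](c2ccc(OS(=O)(=O)C(F)(F)F)cc2)O3)cc1
F7 | step 13 | (S)-4-nitrobenzoate of 28 | C(c1ccccc1)Oc1ccc([C@H]2c3c(OCc4ccccc4)cc(OCc4ccccc4)cc3[C@@H]([C@H](OC(=O)c3ccc(cc3)[N+](=O)[O-])c3ccc(OCc4ccccc4)cc3)[C@@H]2c2cc(OCc3ccccc3)cc3c2[C@@H](c2cc(OCc4ccccc4)cc(OCc4ccccc4)c2)[C@H](c2ccc(OS(=O)(=O)C(F)(F)F)cc2)O3)cc1
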